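**Retrosynthetic overview**
1. Nocomtal ← its MOM/TBS-protected (E)-enal ← ring A methyl ester of the trans-benzodioxane (ester reduction, MnO2, Wittig, acid); the side chain is grown only after both rings exist.
2. Feature used: C4 and C5 of ring A each carry an ether oxygen, and these two oxygens are the heteroatoms of the dioxane that also holds C8' and C7'. A 2-pyrone bound through its C3 oxygen to C8' and an ethynyl ether on the C7' oxygen can therefore form C4–C5 and C1–C6, lose CO2, and close ring A and the dioxane in one operation.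
3. Cycloaddition precursor ← (7'S,8'R) ynol ether alcohol + methyl 3-hydroxy-4-methoxy-2-oxo-2H-pyran-6-carboxylate, by Mitsunobu etherification with inversion at C8' (anti carbinol → syn diether → trans dioxane).
4. Ynol ether alcohol ← anti alcohol (KH/trichloroethylene, protecting-group exchange, n-BuLi) ← aryl ketone by chelation-controlled reduction ← 4-bromo-2-methoxyphenol + methyl (R)-glycerate acetonide (C8' from the chiral pool, C7' by substrate control).
5. Hydroxypyrone ← methyl 4-methoxy-2-oxo-2H-pyran-6-carboxylate (bromination, Miyaura borylation, oxidation) ← methyl (E)-3-methoxybut-2-enoate + dimethyl oxalate. Ring order: the guaiacyl ring is bought; ring A and the dioxane form together in step 14.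

Key step: step 14

Remark: a benzylic alkynyl ether can rearrange by a [3,3] shift near 60 °C and lose ketene by a retro-ene path somewhat above, so the alkyne is unmasked only in step 8 and nothing from step 8 to the end of step 14 is warmed above 40 °C; O9' is carried as a TBS ether, and the pyrone is joined to the C8' oxygen by a Mitsunobu reaction because a copper-mediated C–O coupling would engage the terminal alkyne.

Step 1
Reactants: 1 4-bromo-2-methoxyphenol
Product: 2 4-bromo-2-methoxy-1-(methoxymethoxy)benzene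
Conditions: NaH, MOMCl, DMF, 0 °C → rt
Reagents that add atoms: chloromethyl methyl ether, COCCl
Why: Williamson-type O-alkylation of the phenoxide; the MOM acetal should withstand KH and n-BuLi later and leaves in acid at the end.

Step 2
Reactants: 3 methyl (R)-2,2-dimethyl-1,3-dioxolane-4-carboxylate
Product: 4 (R)-N-methoxy-N,2,2-trimethyl-1,3-dioxolane-4-carboxamide
Conditions: MeNH(OMe)·HCl, i-PrMgCl, THF, −20 °C
Reagents that add atoms: N,O-dimethylhydroxylamine hydrochloride, CNOC.Cl
Why: Weinreb amide formation by aminolysis of the ester with the chloromagnesium amide; the low temperature should leave the α-alkoxy stereocentre (later C8') untouched.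

Step 3
Reactants: 2 4-bromo-2-methoxy-1-(methoxymethoxy)benzene; 4 (R)-N-methoxy-N,2,2-trimethyl-1,3-dioxolane-4-carboxamide
Product: 6 (R)-(2,2-dimethyl-1,3-dioxolan-4-yl)[3-methoxy-4-(methoxymethoxy)phenyl]methanone, via aryllithium 5 (not isolated)
Conditions: 2, n-BuLi, THF, −78 °C; then 4, −78 °C; aq NH4Cl
Reagents that add atoms: none
Why: Bromine–lithium exchange followed by Weinreb ketone synthesis; the chelated tetrahedral adduct stops at the ketone and the α-centre is not enolised at −78 °C.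

Step 4
Reactants: 6 (R)-(2,2-dimethyl-1,3-dioxolan-4-yl)[3-methoxy-4-(methoxymethoxy)phenyl]methanone
Product: 7 (S)-[(4R)-2,2-dimethyl-1,3-dioxolan-4-yl][3-methoxy-4-(methoxymethoxy)phenyl]methanol
Conditions: Zn(BH4)2, Et2O, −30 °C
Reagents that add atoms: none
Why: Chelation-controlled hydride reduction; zinc bridges the carbonyl oxygen and the α-oxygen of the dioxolane, hydride adds past the α-hydrogen and should set C7' as S, anti to C8'.

Step 5
Reactants: 7 (S)-[(4R)-2,2-dimethyl-1,3-dioxolan-4-yl][3-methoxy-4-(methoxymethoxy)phenyl]methanol; 8 trichloroethylene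
Product: 9 (4R)-4-[(S)-{[(E)-1,2-dichloroethenyl]oxy}[3-methoxy-4-(methoxymethoxy)phenyl]methyl]-2,2-dimethyl-1,3-dioxolane
Conditions: KH, THF, 0 °C; then 8, −40 °C → rt
Reagents that add atoms: none
Why: Anti addition of the potassium alkoxide to dichloroacetylene generated in the flask, then protonation, gives the (E)-dichlorovinyl ether with retention at C7'; both acetals are inert to the base and cannot migrate.

Step 6
Reactants: 9 (4R)-4-[(S)-{[(E)-1,2-dichloroethenyl]oxy}[3-methoxy-4-(methoxymethoxy)phenyl]methyl]-2,2-dimethyl-1,3-dioxolane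
Product: 10 (2R,3S)-3-{[(E)-1,2-dichloroethenyl]oxy}-3-[3-methoxy-4-(methoxymethoxy)phenyl]propane-1,2-diol
Conditions: AcOH/H2O (4:1), 40 °C
Reagents that add atoms: none
Why: Acid hydrolysis of the terminal acetonide; the dichlorovinyl ether, a strongly deactivated enol ether, and the aryl MOM ether are expected to survive dilute acetic acid.

Step 7
Reactants: 10 (2R,3S)-3-{[(E)-1,2-dichloroethenyl]oxy}-3-[3-methoxy-4-(methoxymethoxy)phenyl]propane-1,2-diol
Product: 11 (1S,2R)-3-[(tert-butyldimethylsilyl)oxy]-1-{[(E)-1,2-dichloroethenyl]oxy}-1-[3-methoxy-4-(methoxymethoxy)phenyl]propan-2-ol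
Conditions: TBSCl, imidazole, CH2Cl2, 0 °C
Reagents that add atoms: tert-butyldimethylsilyl chloride, CC(C)(C)[Si](C)(C)Cl
Why: Selective silylation of the primary hydroxyl by steric discrimination leaves the C8' carbinol free for the later coupling.

Step 8
Reactants: 11 (1S,2R)-3-[(tert-butyldimethylsilyl)oxy]-1-{[(E)-1,2-dichloroethenyl]oxy}-1-[3-methoxy-4-(methoxymethoxy)phenyl]propan-2-ol
Product: 13 (1S,2R)-3-[(tert-butyldimethylsilyl)oxy]-1-(ethynyloxy)-1-[3-methoxy-4-(methoxymethoxy)phenyl]propan-2-ol, via dilithiated alkynyl ether 12 (not isolated)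
Conditions: n-BuLi (3.3 equiv), THF, −78 °C; H2O, −78 → 0 °C; used at once
Reagents that add atoms: none
Why: Base-induced elimination of HCl to the chloroalkyne followed by chlorine–lithium exchange, the established dichlorovinyl ether route to alkynyl ethers, with one extra equivalent of base holding the C8' hydroxyl as a spectator lithium alkoxide; neither stereocentre is touched.

Step 9
Reactants: 14 methyl (E)-3-methoxybut-2-enoate; 15 dimethyl oxalate
Product: 17 methyl 4-methoxy-2-oxo-2H-pyran-6-carboxylate, via open-chain keto diester 16 (not isolated)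
Conditions: LiN(i-Pr)2 (2.2 equiv), THF, −78 °C; 15, −78 → 0 °C; aq HCl; then TsOH (cat.), toluene, 80 °C
Reagents that add atoms: none
Why: Vinylogous (γ) Claisen condensation of the lithium dienolate with the oxalate, then acid-catalysed lactonisation of the enol onto the cis ester, closes the 2-pyrone.

Step 10
Reactants: 17 methyl 4-methoxy-2-oxo-2H-pyran-6-carboxylate
Product: 18 methyl 3-bromo-4-methoxy-2-oxo-2H-pyran-6-carboxylate
Conditions: NBS, MeCN, rt
Reagents that add atoms: N-bromosuccinimide, O=C1CCC(=O)N1Br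
Why: Electrophilic bromination at C3, the β-carbon of the C4 enol ether; C5 is deactivated by the C6 ester.

Step 11
Reactants: 18 methyl 3-bromo-4-methoxy-2-oxo-2H-pyran-6-carboxylate
Product: 19 methyl 4-methoxy-2-oxo-3-(4,4,5,5-tetramethyl-1,3,2-dioxaborolan-2-yl)-2H-pyran-6-carboxylate
Conditions: B2pin2, Pd(dppf)Cl2 (5 mol %), KOAc, 1,4-dioxane, 80 °C
Reagents that add atoms: bis(pinacolato)diboron, CC1(C)OB(OC1(C)C)B1OC(C)(C)C(C)(C)O1
Why: Miyaura borylation of the vinylic bromide; acetate is too weak a base to open the pyrone.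

Step 12
Reactants: 19 methyl 4-methoxy-2-oxo-3-(4,4,5,5-tetramethyl-1,3,2-dioxaborolan-2-yl)-2H-pyran-6-carboxylate
Product: 20 methyl 3-hydroxy-4-methoxy-2-oxo-2H-pyran-6-carboxylate
Conditions: 30% H2O2, NaHCO3, THF/H2O, 0 °C; acidify to pH 3
Reagents that add atoms: hydrogen peroxide, OO
Why: Oxidation of the C–B bond by 1,2-shift of the pyranyl group from boron to oxygen under nearly neutral conditions gives the 3-hydroxypyrone, a stable acidic enol.

Step 13
Reactants: 13 (1S,2R)-3-[(tert-butyldimethylsilyl)oxy]-1-(ethynyloxy)-1-[3-methoxy-4-(methoxymethoxy)phenyl]propan-2-ol; 20 methyl 3-hydroxy-4-methoxy-2-oxo-2H-pyran-6-carboxylate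
Product: 21 methyl 3-{[(1S,2S)-3-[(tert-butyldimethylsilyl)oxy]-1-(ethynyloxy)-1-[3-methoxy-4-(methoxymethoxy)phenyl]propan-2-yl]oxy}-4-methoxy-2-oxo-2H-pyran-6-carboxylate
Conditions: PPh3, DIAD (betaine preformed), toluene, 0 °C → rt
Reagents that add atoms: none
Why: Mitsunobu etherification: the acidic pyranol is alkylated on oxygen by the activated C8' carbinol in an SN2 displacement that inverts C8' from R to S, so the anti carbinol gives the syn diether; preforming the betaine keeps free azodicarboxylate away from the ynol ether.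

Step 14
Reactants: 21 methyl 3-{[(1S,2S)-3-[(tert-butyldimethylsilyl)oxy]-1-(ethynyloxy)-1-[3-methoxy-4-(methoxymethoxy)phenyl]propan-2-yl]oxy}-4-methoxy-2-oxo-2H-pyran-6-carboxylate
Product: 23 methyl (2S,3S)-3-{[(tert-butyldimethylsilyl)oxy]methyl}-5-methoxy-2-[3-methoxy-4-(methoxymethoxy)phenyl]-2,3-dihydro-1,4-benzodioxine-7-carboxylate, via bridged lactone 22 (not isolated)
Conditions: Yb(fod)3 (10 mol %), 4 Å MS, toluene (0.01 M), 25 → 40 °C
Reagents that add atoms: none
Why: Proposed new method: the electron-rich ynol ether adds across C3 and C6 of the ester-bearing 2-pyrone, whose LUMO is lowered further by ytterbium chelated between the lactone carbonyl and the C3 ether oxygen, in an inverse-demand intramolecular [4+2] reaction, and the bridged lactone 22 then loses CO2 by retro-[4+2] to give the benzene ring without any oxidation step; the closest known reactions are intramolecular 2-pyrone–alkyne Diels–Alder/decarboxylation sequences and lanthanide-catalysed cycloadditions of electron-poor 2-pyrones with enol ethers. Ring A closes by this cycloaddition–cycloreversion pair (new bonds C4–C5 and C1–C6), and the dioxane closes in the same event as the six-membered ring fused across the new C4–C5 bond, the only mode the four-atom O–C8'–C7'–O tether allows. No stereocentre is formed; C7' and C8' are not touched and should pass from the syn diether into the trans-diequatorial dioxane. The step needs regioselectivity, which the tether fixes because the oxygen-bearing alkyne carbon can reach only pyrone C3 and the terminal carbon only C6, and it needs chemoselectivity over the [3,3] shift and retro-ene fragmentation open to a benzylic alkynyl ether, which catalysis at no more than 40 °C and high dilution are meant to secure.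

Step 15
Reactants: 23 methyl (2S,3S)-3-{[(tert-butyldimethylsilyl)oxy]methyl}-5-methoxy-2-[3-methoxy-4-(methoxymethoxy)phenyl]-2,3-dihydro-1,4-benzodioxine-7-carboxylate
Product: 24 [(2S,3S)-3-{[(tert-butyldimethylsilyl)oxy]methyl}-5-methoxy-2-[3-methoxy-4-(methoxymethoxy)phenyl]-2,3-dihydro-1,4-benzodioxin-7-yl]methanol
Conditions: i-Bu2AlH, CH2Cl2, −78 °C
Reagents that add atoms: none
Why: Hydride reduction of the aryl ester to the benzylic alcohol; the silyl ether, the acetal and the dioxane are inert.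

Step 16
Reactants: 24 [(2S,3S)-3-{[(tert-butyldimethylsilyl)oxy]methyl}-5-methoxy-2-[3-methoxy-4-(methoxymethoxy)phenyl]-2,3-dihydro-1,4-benzodioxin-7-yl]methanol
Product: 25 (2S,3S)-3-{[(tert-butyldimethylsilyl)oxy]methyl}-5-methoxy-2-[3-methoxy-4-(methoxymethoxy)phenyl]-2,3-dihydro-1,4-benzodioxine-7-carbaldehyde
Conditions: MnO2, CH2Cl2, rt
Reagents that add atoms: none
Why: Selective oxidation of the benzylic alcohol by MnO2; no other oxidisable hydroxyl is free.

Step 17
Reactants: 25 (2S,3S)-3-{[(tert-butyldimethylsilyl)oxy]methyl}-5-methoxy-2-[3-methoxy-4-(methoxymethoxy)phenyl]-2,3-dihydro-1,4-benzodioxine-7-carbaldehyde; 26 (triphenylphosphoranylidene)acetaldehyde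
Product: 27 (E)-3-[(2S,3S)-3-{[(tert-butyldimethylsilyl)oxy]methyl}-5-methoxy-2-[3-methoxy-4-(methoxymethoxy)phenyl]-2,3-dihydro-1,4-benzodioxin-7-yl]prop-2-enal
Conditions: 26 (1.2 equiv), toluene, 80 °C
Reagents that add atoms: none
Why: Wittig olefination with the stabilised formyl ylide should give the (E)-enal; only a small excess is used to limit a second homologation.

Step 18
Reactants: 27 (E)-3-[(2S,3S)-3-{[(tert-butyldimethylsilyl)oxy]methyl}-5-methoxy-2-[3-methoxy-4-(methoxymethoxy)phenyl]-2,3-dihydro-1,4-benzodioxin-7-yl]prop-2-enal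
Product: 28 (7'S,8'S)-nocomtal, (E)-3-[(2S,3S)-2-(4-hydroxy-3-methoxyphenyl)-3-(hydroxymethyl)-5-methoxy-2,3-dihydro-1,4-benzodioxin-7-yl]prop-2-enal
Conditions: 3 M HCl, THF, 40 °C
Reagents that add atoms: none
Why: Acid hydrolysis of the phenolic MOM acetal and of the primary silyl ether; the trans dioxane is the thermodynamically preferred isomer and is expected to hold.

**Compound list**
1 | 4-bromo-2-methoxyphenol | COc1cc(Br)ccc1O | starting material
2 | 4-bromo-2-methoxy-1-(methoxymethoxy)benzene | COCOc1ccc(Br)cc1OC | intermediate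
3 | methyl (R)-2,2-dimethyl-1,3-dioxolane-4-carboxylate | COC(=O)[C@H]1COC(C)(C)O1 | starting material
4 | (R)-N-methoxy-N,2,2-trimethyl-1,3-dioxolane-4-carboxamide | CON(C)C(=O)[C@H]1COC(C)(C)O1 | intermediate
5 | [3-methoxy-4-(methoxymethoxy)phenyl]lithium (not isolated) | [Li]c1ccc(OCOC)c(OC)c1 | intermediate
6 | (R)-(2,2-dimethyl-1,3-dioxolan-4-yl)[3-methoxy-4-(methoxymethoxy)phenyl]methanone | COCOc1ccc(cc1OC)C(=O)[C@H]1COC(C)(C)O1 | intermediate
7 | (S)-[(4R)-2,2-dimethyl-1,3-dioxolan-4-yl][3-methoxy-4-(methoxymethoxy)phenyl]methanol | COCOc1ccc(cc1OC)[C@H](O)[C@H]1COC(C)(C)O1 | intermediate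
8 | trichloroethylene | ClC=C(Cl)Cl | starting material
9 | (4R)-4-[(S)-{[(E)-1,2-dichloroethenyl]oxy}[3-methoxy-4-(methoxymethoxy)phenyl]methyl]-2,2-dimethyl-1,3-dioxolane | COCOc1ccc(cc1OC)[C@H](O/C(Cl)=C\Cl)[C@H]1COC(C)(C)O1 | intermediate
10 | (2R,3S)-3-{[(E)-1,2-dichloroethenyl]oxy}-3-[3-methoxy-4-(methoxymethoxy)phenyl]propane-1,2-diol | COCOc1ccc(cc1OC)[C@H](O/C(Cl)=C\Cl)[C@H](O)CO | intermediate
11 | (1S,2R)-3-[(tert-butyldimethylsilyl)oxy]-1-{[(E)-1,2-dichloroethenyl]oxy}-1-[3-methoxy-4-(methoxymethoxy)phenyl]propan-2-ol | COCOc1ccc(cc1OC)[C@H](O/C(Cl)=C\Cl)[C@H](O)CO[Si](C)(C)C(C)(C)C | intermediate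
12 | lithium (2R,3S)-1-[(tert-butyldimethylsilyl)oxy]-3-[(lithioethynyl)oxy]-3-[3-methoxy-4-(methoxymethoxy)phenyl]propan-2-olate (not isolated) | COCOc1ccc(cc1OC)[C@H](OC#C[Li])[C@H](O[Li])CO[Si](C)(C)C(C)(C)C | intermediate
13 | (1S,2R)-3-[(tert-butyldimethylsilyl)oxy]-1-(ethynyloxy)-1-[3-methoxy-4-(methoxymethoxy)phenyl]propan-2-ol | COCOc1ccc(cc1OC)[C@H](OC#C)[C@H](O)CO[Si](C)(C)C(C)(C)C | intermediate
14 | methyl (E)-3-methoxybut-2-enoate | C/C(OC)=C\C(=O)OC | starting material
15 | dimethyl oxalate | COC(=O)C(=O)OC | starting material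
16 | dimethyl (E)-4-methoxy-2-oxohex-4-enedioate (not isolated; drawn in the geometry that lactonises) | COC(=O)C(=O)C/C(OC)=C\C(=O)OC | intermediate
17 | methyl 4-methoxy-2-oxo-2H-pyran-6-carboxylate | COC(=O)C1=CC(OC)=CC(=O)O1 | intermediate
18 | methyl 3-bromo-4-methoxy-2-oxo-2H-pyran-6-carboxylate | COC(=O)C1=CC(OC)=C(Br)C(=O)O1 | intermediate
19 | methyl 4-methoxy-2-oxo-3-(4,4,5,5-tetramethyl-1,3,2-dioxaborolan-2-yl)-2H-pyran-6-carboxylate | COC(=O)C1=CC(OC)=C(B2OC(C)(C)C(C)(C)O2)C(=O)O1 | intermediate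
20 | methyl 3-hydroxy-4-methoxy-2-oxo-2H-pyran-6-carboxylate | COC(=O)C1=CC(OC)=C(O)C(=O)O1 | intermediate
21 | methyl 3-{[(1S,2S)-3-[(tert-butyldimethylsilyl)oxy]-1-(ethynyloxy)-1-[3-methoxy-4-(methoxymethoxy)phenyl]propan-2-yl]oxy}-4-methoxy-2-oxo-2H-pyran-6-carboxylate | COCOc1ccc(cc1OC)[C@H](OC#C)[C@@H](OC1=C(OC)C=C(OC1=O)C(=O)OC)CO[Si](C)(C)C(C)(C)C | intermediate
22 | dioxane-fused 2-oxabicyclo[2.2.2]octa-5,7-dien-3-one cycloadduct of 21 (not isolated; either bridgehead configuration gives 23) | COCOc1ccc(cc1OC)[C@@H]2OC3=CC4(C(=O)OC)C=C(OC)C3(O[C@H]2CO[Si](C)(C)C(C)(C)C)C(=O)O4 | intermediate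
23 | methyl (2S,3S)-3-{[(tert-butyldimethylsilyl)oxy]methyl}-5-methoxy-2-[3-methoxy-4-(methoxymethoxy)phenyl]-2,3-dihydro-1,4-benzodioxine-7-carboxylate | COCOc1ccc(cc1OC)[C@@H]2Oc3cc(cc(OC)c3O[C@H]2CO[Si](C)(C)C(C)(C)C)C(=O)OC | intermediate
24 | [(2S,3S)-3-{[(tert-butyldimethylsilyl)oxy]methyl}-5-methoxy-2-[3-methoxy-4-(methoxymethoxy)phenyl]-2,3-dihydro-1,4-benzodioxin-7-yl]methanol | COCOc1ccc(cc1OC)[C@@H]2Oc3cc(CO)cc(OC)c3O[C@H]2CO[Si](C)(C)C(C)(C)C | intermediate
25 | (2S,3S)-3-{[(tert-butyldimethylsilyl)oxy]methyl}-5-methoxy-2-[3-methoxy-4-(methoxymethoxy)phenyl]-2,3-dihydro-1,4-benzodioxine-7-carbaldehyde | COCOc1ccc(cc1OC)[C@@H]2Oc3cc(C=O)cc(OC)c3O[C@H]2CO[Si](C)(C)C(C)(C)C | intermediate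
26 | (triphenylphosphoranylidene)acetaldehyde | O=CC=P(c1ccccc1)(c1ccccc1)c1ccccc1 | starting material
27 | (E)-3-[(2S,3S)-3-{[(tert-butyldimethylsilyl)oxy]methyl}-5-methoxy-2-[3-methoxy-4-(methoxymethoxy)phenyl]-2,3-dihydro-1,4-benzodioxin-7-yl]prop-2-enal | COCOc1ccc(cc1OC)[C@@H]2Oc3cc(/C=C/C=O)cc(OC)c3O[C@H]2CO[Si](C)(C)C(C)(C)C | intermediate
28 | (7'S,8'S)-nocomtal | COc1cc([C@@H]2Oc3cc(/C=C/C=O)cc(OC)c3O[C@H]2CO)ccc1O | target

**Step count**
Total: 18 steps. Longest linear sequence: 13 steps (steps 2–8 and 13–18, from 3; the pyrone branch is steps 9–12).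

**Steps most likely to fail**

1. Step 14. The benzylic alkynyl ether may rearrange by a [3,3] shift through the electron-rich aryl ring, fragment by retro-ene loss of ketene, or be hydrated by traces of acid, faster than the donor-substituted pyrone undergoes cycloaddition. Fallback (known chemistry, ring A brought in ready-made): it sets out from 13. Mitsunobu etherification of 13 with commercial methyl 3-bromo-4-hydroxy-5-methoxybenzoate (COC(=O)c1cc(Br)c(O)c(OC)c1; PPh3, DIAD, toluene, 0 °C) should give, with the same inversion at C8', methyl 3-bromo-4-{[(1S,2S)-3-[(tert-butyldimethylsilyl)oxy]-1-(ethynyloxy)-1-[3-methoxy-4-(methoxymethoxy)phenyl]propan-2-yl]oxy}-5-methoxybenzoate F1. Hydration of the ynol ether with a trace of PPTS in wet THF at 0 °C should turn it into the C7' acetate, methyl 4-{[(1S,2S)-1-(acetyloxy)-3-[(tert-butyldimethylsilyl)oxy]-1-[3-methoxy-4-(methoxymethoxy)phenyl]propan-2-yl]oxy}-3-bromo-5-methoxybenzoate F2, and K2CO3 in MeOH at 0 °C should free the C7' alcohol, methyl 3-bromo-4-{[(1S,2S)-3-[(tert-butyldimethylsilyl)oxy]-1-hydroxy-1-[3-methoxy-4-(methoxymethoxy)phenyl]propan-2-yl]oxy}-5-methoxybenzoate F3. Palladium-catalysed intramolecular C–O coupling of the secondary alcohol with the aryl bromide (Pd(OAc)2, 2-(di-tert-butylphosphino)-1,1'-binaphthyl, Cs2CO3, toluene, 70 °C), which does not touch the carbinol carbon, should close the dioxane and bring the route back at 23.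

2. Step 13. Displacement at the hindered, doubly β-oxygenated C8' oxyphosphonium ion by the weakly nucleophilic pyranolate may be outrun by elimination or by addition of the betaine or the acidic pyranol to the ynol ether. Fallback (sulfonate displacement by a preformed anion, no phosphine or azo reagent): it sets out from 13. Tf2O and 2,6-di-tert-butyl-4-methylpyridine in CH2Cl2 at −78 °C should give (1S,2R)-3-[(tert-butyldimethylsilyl)oxy]-1-(ethynyloxy)-1-[3-methoxy-4-(methoxymethoxy)phenyl]propan-2-yl trifluoromethanesulfonate F4, and the cesium salt of 20 (Cs2CO3, DMF, −20 → 0 °C) should displace the triflate with inversion at C8' and return to the route at 21.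

3. Step 8. The neighbouring lithium alkoxide may add to the chloroalkyne formed on the way, or the free hydroxyl may add across the new ynol ether during work-up, before the labile product is used. Fallback (hydroxyl masked during the elimination): it sets out from 11. TMSCl and imidazole in CH2Cl2 at 0 °C should give (1S,2R)-3-[(tert-butyldimethylsilyl)oxy]-1-{[(E)-1,2-dichloroethenyl]oxy}-1-[3-methoxy-4-(methoxymethoxy)phenyl]-2-[(trimethylsilyl)oxy]propane F5. n-BuLi (2.3 equiv) in THF at −78 °C followed by water should give (1S,2R)-3-[(tert-butyldimethylsilyl)oxy]-1-(ethynyloxy)-1-[3-methoxy-4-(methoxymethoxy)phenyl]-2-[(trimethylsilyl)oxy]propane F6. K2CO3 in MeOH at 0 °C should remove only the secondary trimethylsilyl ether and return to the route at 13.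

**Further compounds**
F1 | step 14 | methyl 3-bromo-4-{[(1S,2S)-3-[(tert-butyldimethylsilyl)oxy]-1-(ethynyloxy)-1-[3-methoxy-4-(methoxymethoxy)phenyl]propan-2-yl]oxy}-5-methoxybenzoate | COCOc1ccc(cc1OC)[C@H](OC#C)[C@@H](Oc1c(Br)cc(cc1OC)C(=O)OC)CO[Si](C)(C)C(C)(C)C
F2 | step 14 | methyl 4-{[(1S,2S)-1-(acetyloxy)-3-[(tert-butyldimethylsilyl)oxy]-1-[3-methoxy-4-(methoxymethoxy)phenyl]propan-2-yl]oxy}-3-bromo-5-methoxybenzoate | COCOc1ccc(cc1OC)[C@H](OC(C)=O)[C@@H](Oc1c(Br)cc(cc1OC)C(=O)OC)CO[Si](C)(C)C(C)(C)C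
F3 | step 14 | methyl 3-bromo-4-{[(1S,2S)-3-[(tert-butyldimethylsilyl)oxy]-1-hydroxy-1-[3-methoxy-4-(methoxymethoxy)phenyl]propan-2-yl]oxy}-5-methoxybenzoate | COCOc1ccc(cc1OC)[C@H](O)[C@@H](Oc1c(Br)cc(cc1OC)C(=O)OC)CO[Si](C)(C)C(C)(C)C
F4 | step 13 | (1S,2R)-3-[(tert-butyldimethylsilyl)oxy]-1-(ethynyloxy)-1-[3-methoxy-4-(methoxymethoxy)phenyl]propan-2-yl trifluoromethanesulfonate | COCOc1ccc(cc1OC)[C@H](OC#C)[C@H](OS(=O)(=O)C(F)(F)F)CO[Si](C)(C)C(C)(C)C
F5 | step 8 | (1S,2R)-3-[(tert-butyldimethylsilyl)oxy]-1-{[(E)-1,2-dichloroethenyl]oxy}-1-[3-methoxy-4-(methoxymethoxy)phenyl]-2-[(trimethylsilyl)oxy]propane | COCOc1ccc(cc1OC)[C@H](O/C(Cl)=C\Cl)[C@H](O[Si](C)(C)C)CO[Si](C)(C)C(C)(C)C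
F6 | step 8 | (1S,2R)-3-[(tert-butyldimethylsilyl)oxy]-1-(ethynyloxy)-1-[3-methoxy-4-(methoxymethoxy)phenyl]-2-[(trimethylsilyl)oxy]propane | COCOc1ccc(cc1OC)[C@H](OC#C)[C@H](O[Si](C)(C)C)CO[Si](C)(C)C(C)(C)C
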